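**Retrosynthetic overview**

1. Target 21 ⇐ acid removal of two PMB groups ⇐ phenol deacetylation ⇐ double acylation of O4 and O5 of quinate 15 (O3 and the carboxyl PMB-masked) with 4-acetoxycinnamoyl chloride 18.
2. 15 ⇐ quinide 11 by O3-selective alkylation on the rigid lactone, then lactone opening; 11 ⇐ osmylation of alkene lactone 10 ⇐ HBr loss from bromolactone 9.
3. Key disconnection: the C5–O bond and the C7–O–C5 γ-lactone of 9, made by bromolactonisation of (S)-1-hydroxycyclohex-3-ene-1-carboxylic acid 8. The feature used is that the carboxyl carbon C7 on C1 and O5 are cis-1,3 on the cyclohexane ring, so they close to the five-membered lactone ring of a 6-oxabicyclo[3.2.1]octan-7-one, which relays C1 to C5 and C4 and then shields one face for C3/C4.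
4. 8 ⇐ auxiliary-controlled Diels–Alder of buta-1,3-diene with (2R)-2-tert-butyl-5-methylidene-1,3-dioxolan-4-one 5, made from (R)-lactic acid and pivalaldehyde.
5. Ring order: dioxolanone (auxiliary, step 1) → cyclohexene (step 3) → bridging γ-lactone (step 5, reopened in step 9).

Key step: step 5

Remark: ring positions are numbered as in quinic acid throughout (C1 quaternary, C7 the carboxyl carbon; O3 and O4 on the face of the C1 hydroxyl, O5 on the face of C7). Butadiene is assumed to add to dienophile 5 anti to the tert-butyl group, as is general for this class of dioxolanone dienophile.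

**Route**

Step 1
Reactants: 1 (R)-lactic acid; 2 pivalaldehyde
Product: 3 (2R,5R)-2-tert-butyl-5-methyl-1,3-dioxolan-4-one (cis)
Conditions: TsOH·H2O (cat.), H2SO4 (cat.), pentane, reflux, Dean–Stark; recryst. Et2O/pentane, −78 °C
Reagents that add atoms: none
Why: Acid-catalysed acetalisation of the α-hydroxy acid with azeotropic water removal should give the 1,3-dioxolan-4-one, the new acetal centre C2 being set cis to the methyl group under thermodynamic control and the cis isomer being enriched by low-temperature crystallisation, which matters because the trans isomer would later give the enantiomeric dienophile.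

Step 2
Reactants: 3 (2R,5R)-2-tert-butyl-5-methyl-1,3-dioxolan-4-one
Product: 5 (2R)-2-tert-butyl-5-methylidene-1,3-dioxolan-4-one, via 5-bromo-5-methyl dioxolanone 4 (not isolated)
Conditions: NBS (1.05 equiv), AIBN (cat.), CCl4 or PhCF3, reflux; filter; then Et3N (1.5 equiv), 0 °C → rt
Reagents that add atoms: N-bromosuccinimide, O=C1CCC(=O)N1Br (its bromine is carried only by intermediate 4)
Why: Wohl–Ziegler radical bromination should occur at the captodatively stabilised C5–H and E2 loss of HBr towards the methyl group then gives the exocyclic enol ester, so that C5 is erased and the untouched acetal centre C2 carries all the chirality.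

Step 3
Reactants: 5 (2R)-2-tert-butyl-5-methylidene-1,3-dioxolan-4-one; 6 buta-1,3-diene
Product: 7 (2R,5S)-2-tert-butyl-1,3-dioxaspiro[4.5]dec-7-en-4-one
Conditions: 6 (5 equiv), BHT (cat.), toluene, sealed tube, 80 °C
Reagents that add atoms: none
Why: Thermal Diels–Alder cycloaddition of a 2-acyloxyacrylate-type dienophile, in which the tert-butyl group shields one face of the exocyclic alkene so that butadiene should add anti to it and set the spiro carbon (future C1) as S; the symmetric diene raises no regio- or endo/exo question, and any minor diastereomer can be removed here by chromatography or crystallisation.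

Step 4
Reactants: 7 (2R,5S)-2-tert-butyl-1,3-dioxaspiro[4.5]dec-7-en-4-one
Product: 8 (S)-1-hydroxycyclohex-3-ene-1-carboxylic acid
Conditions: LiOH·H2O (2.5 equiv), THF/H2O 3:1, 0 °C → rt; then 1 M HCl to pH 2
Reagents that add atoms: water, O (delivered as hydroxide; its oxygen ends in the carboxyl group)
Why: Saponification of the acetal-type lactone, after which the hemiacetal alkoxide collapses to pivalaldehyde and the α-hydroxy carboxylate; no bond to C1 is broken, so the S configuration is retained.

Step 5
Reactants: 8 (S)-1-hydroxycyclohex-3-ene-1-carboxylic acid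
Product: 9 (1S,4R,5R)-4-bromo-1-hydroxy-6-oxabicyclo[3.2.1]octan-7-one (4-bromo-3,4-dideoxyquinide, Br trans to the lactone oxygen)
Conditions: NBS (1.05 equiv), NaHCO3 (1.1 equiv), THF/H2O 3:1, 0 °C, dark
Reagents that add atoms: N-bromosuccinimide, O=C1CCC(=O)N1Br
Why: NBS transfers Br+ reversibly to either face of the C4=C5 alkene, but only the bromonium ion on the face opposite the C1 carboxylate is captured, by anti attack of a carboxylate oxygen at C5; this is the classical bromolactonisation of a cyclohex-3-enecarboxylic acid. The γ-lactone ring (O–C7–C1–C6–C5) closes in the 5-exo-tet mode through a chair with the carboxylate axial, giving the 6-oxabicyclo[3.2.1]octan-7-one, whereas attack at C4 would be 6-endo and give a bicyclo[2.2.2] δ-lactone. C5 is set by the tether, since the new C5–O bond must lie on the face of C7 (cis to the carboxyl, as in the target), and C4 is set by the anti opening of the bromonium ion (Br trans-diaxial to O5), so both new centres derive from C1 alone. The step needs regioselectivity for C5, secured by ring size, and chemoselectivity for the carboxylate over the tertiary C1 hydroxyl and water, secured by bicarbonate (carboxylate as the best oxygen nucleophile) and by the fact that the hydroxyl could reach only C4, through a boat and on the other bromonium face. Facial selectivity is self-correcting because the unproductive bromonium ion reverts to alkene.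

Step 6
Reactants: 9 (1S,4R,5R)-4-bromo-1-hydroxy-6-oxabicyclo[3.2.1]octan-7-one
Product: 10 (1S,5R)-1-hydroxy-6-oxabicyclo[3.2.1]oct-3-en-7-one
Conditions: DBU (2 equiv), toluene, 110 °C
Reagents that add atoms: none
Why: E2 dehydrobromination, in which the axial C4–Br of the rigid chair is antiperiplanar only to the axial hydrogen on C3 (H5 is syn to bromine), so the alkene should form at C3=C4 and not towards the lactone oxygen, with C1 and C5 untouched.

Step 7
Reactants: 10 (1S,5R)-1-hydroxy-6-oxabicyclo[3.2.1]oct-3-en-7-one
Product: 11 quinide, (1S,3R,4R,5R)-1,3,4-trihydroxy-6-oxabicyclo[3.2.1]octan-7-one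
Conditions: OsO4 (2 mol%), NMO (1.5 equiv), acetone/H2O 5:1, rt; aq. Na2SO3
Reagents that add atoms: osmium tetroxide, O=[Os](=O)(=O)=O (catalytic carrier of both oxygens); N-methylmorpholine N-oxide, C[N+]1([O-])CCOCC1; water, O
Why: Upjohn syn-dihydroxylation, in which osmium should add to the C3=C4 face opposite the lactone bridge that covers the other face of the carbocycle, placing O3 and O4 cis to each other and trans to O5 (on the face of the C1 hydroxyl) in one suprafacial event.

Step 8
Reactants: 11 quinide
Product: 13 3-O-(4-methoxybenzyl)quinide, via 3,4-O-dibutylstannylene acetal 12 (not isolated)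
Conditions: Bu2SnO (1.1 equiv), toluene, reflux, Dean–Stark; then PMBCl (1.2 equiv), CsF (1.5 equiv), DMF, rt
Reagents that add atoms: 4-methoxybenzyl chloride, COc1ccc(CCl)cc1; dibutyltin oxide, CCCC[Sn](=O)CCCC (tin only in intermediate 12)
Why: Regioselective O-alkylation through a dibutylstannylene acetal, in which the cis-3,4-diol forms the five-membered stannylene and fluoride-promoted alkylation should take place at the equatorial O3 and not at the axial O4 flanked by the lactone, while the tertiary O1 is not activated by tin and no stereocentre is touched.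

Step 9
Reactants: 13 3-O-(4-methoxybenzyl)quinide
Product: 15 4-methoxybenzyl 3-O-(4-methoxybenzyl)quinate, via caesium 3-O-(4-methoxybenzyl)quinate 14 (not isolated)
Conditions: CsOH·H2O (1.0 equiv), THF/H2O 3:1, 0 °C; evaporate; then PMBCl (1.2 equiv), DMF, rt
Reagents that add atoms: caesium hydroxide, [Cs+].[OH-]; 4-methoxybenzyl chloride, COc1ccc(CCl)cc1
Why: Saponification of the strained bicyclic γ-lactone by acyl–oxygen cleavage frees O5 with retention, and SN2 O-alkylation of the caesium carboxylate by the benzylic chloride gives the ester; the ether on O3 cannot migrate under base and the neutral hydroxyls are not alkylated.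

Step 10
Reactants: 16 p-coumaric acid
Product: 17 (E)-4-acetoxycinnamic acid
Conditions: Ac2O (2.5 equiv), pyridine, rt; aq. HCl work-up
Reagents that add atoms: acetic anhydride, CC(=O)OC(C)=O
Why: O-Acetylation of the phenol (any mixed anhydride at the carboxyl is hydrolysed on aqueous work-up) masks the nucleophilic phenol before acid chloride formation.

Step 11
Reactants: 17 (E)-4-acetoxycinnamic acid
Product: 18 (E)-4-acetoxycinnamoyl chloride
Conditions: (COCl)2 (1.5 equiv), DMF (cat.), CH2Cl2, 0 °C → rt; evaporate
Reagents that add atoms: oxalyl chloride, O=C(Cl)C(=O)Cl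
Why: Vilsmeier-catalysed conversion of the acid into the acid chloride, to which the aryl acetate and the E-alkene are inert.

Step 12
Reactants: 15 4-methoxybenzyl 3-O-(4-methoxybenzyl)quinate; 18 (E)-4-acetoxycinnamoyl chloride
Product: 19 4-methoxybenzyl 4,5-bis-O-[(E)-4-acetoxycinnamoyl]-3-O-(4-methoxybenzyl)quinate
Conditions: 18 (3 equiv), pyridine (6 equiv), DMAP (0.2 equiv), CH2Cl2, 0 °C → rt
Reagents that add atoms: none
Why: DMAP-catalysed O-acylation via the acylpyridinium ion should esterify the two equatorial secondary hydroxyls O4 and O5, while the axial tertiary O1–H next to the ester reacts far more slowly and O3 is blocked; no stereocentre is touched.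

Step 13
Reactants: 19 4-methoxybenzyl 4,5-bis-O-[(E)-4-acetoxycinnamoyl]-3-O-(4-methoxybenzyl)quinate
Product: 20 3-O-(4-methoxybenzyl) derivative of the target's 4-methoxybenzyl ester
Conditions: N2H4·AcOH (2.5 equiv), DMF, 0 °C → rt
Reagents that add atoms: none
Why: Chemoselective hydrazinolysis of the aryl acetates, which are much better acyl donors than the hindered secondary cinnamates or the tertiary PMB ester; with O3 blocked and O1 trans to O5 there is no free hydroxyl to which a coumaroyl group could migrate under these mildly basic conditions.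

Step 14
Reactants: 20 3-O-(4-methoxybenzyl) derivative of the target's 4-methoxybenzyl ester
Product: 21 target
Conditions: TFA/CH2Cl2 1:4, anisole (10 equiv), 0 °C → rt
Reagents that add atoms: none
Why: Acidolysis (SN1) of the PMB ether and PMB ester with anisole as cation trap should release O3–H and the carboxylic acid under non-basic conditions, where acyl migration and ester cleavage are slow; no stereocentre is involved.

**Compound list**

1 | (R)-lactic acid | C[C@@H](O)C(=O)O | starting material
2 | pivalaldehyde (2,2-dimethylpropanal) | CC(C)(C)C=O | starting material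
3 | (2R,5R)-2-tert-butyl-5-methyl-1,3-dioxolan-4-one (cis) | C[C@H]1O[C@@H](C(C)(C)C)OC1=O | intermediate
4 | (2S,5S)-5-bromo-2-tert-butyl-5-methyl-1,3-dioxolan-4-one (Br trans to tert-butyl; C5 configuration of no consequence) | C[C@@]1(Br)O[C@@H](C(C)(C)C)OC1=O | intermediate (not isolated)
5 | (2R)-2-tert-butyl-5-methylidene-1,3-dioxolan-4-one | C=C1O[C@@H](C(C)(C)C)OC1=O | intermediate
6 | buta-1,3-diene | C=CC=C | starting material
7 | (2R,5S)-2-tert-butyl-1,3-dioxaspiro[4.5]dec-7-en-4-one | C1=CCC[C@]2(O[C@@H](C(C)(C)C)OC2=O)C1 | intermediate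
8 | (S)-1-hydroxycyclohex-3-ene-1-carboxylic acid | C1=CCC[C@@](O)(C(=O)O)C1 | intermediate
9 | (1S,4R,5R)-4-bromo-1-hydroxy-6-oxabicyclo[3.2.1]octan-7-one | Br[C@@H]1CC[C@@](O)(C(=O)O2)C[C@H]12 | intermediate
10 | (1S,5R)-1-hydroxy-6-oxabicyclo[3.2.1]oct-3-en-7-one | C1=CC[C@@](O)(C(=O)O2)C[C@H]12 | intermediate
11 | quinide, (1S,3R,4R,5R)-1,3,4-trihydroxy-6-oxabicyclo[3.2.1]octan-7-one | O[C@@H]1[C@H](O)C[C@@](O)(C(=O)O2)C[C@H]12 | intermediate
12 | 3,4-O-dibutylstannylene acetal of quinide | CCCC[Sn]1(CCCC)O[C@@H]2[C@H](O1)C[C@@](O)(C(=O)O3)C[C@H]23 | intermediate (not isolated)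
13 | 3-O-(4-methoxybenzyl)quinide, (1S,3R,4R,5R)-1,4-dihydroxy-3-[(4-methoxyphenyl)methoxy]-6-oxabicyclo[3.2.1]octan-7-one | O[C@@H]1[C@H](OCc3ccc(OC)cc3)C[C@@](O)(C(=O)O2)C[C@H]12 | intermediate
14 | caesium 3-O-(4-methoxybenzyl)quinate | O[C@@H]1[C@H](OCc2ccc(OC)cc2)C[C@@](O)(C(=O)[O-])C[C@H]1O.[Cs+] | intermediate (not isolated)
15 | 4-methoxybenzyl 3-O-(4-methoxybenzyl)quinate (natural quinic acid configuration; O1, O4, O5 free) | O[C@@H]1[C@H](OCc2ccc(OC)cc2)C[C@@](O)(C(=O)OCc2ccc(OC)cc2)C[C@H]1O | intermediate
16 | p-coumaric acid, (E)-3-(4-hydroxyphenyl)prop-2-enoic acid | OC(=O)/C=C/c1ccc(O)cc1 | starting material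
17 | (E)-4-acetoxycinnamic acid | CC(=O)Oc1ccc(/C=C/C(=O)O)cc1 | intermediate
18 | (E)-4-acetoxycinnamoyl chloride | CC(=O)Oc1ccc(/C=C/C(Cl)=O)cc1 | intermediate
19 | 4-methoxybenzyl 4,5-bis-O-[(E)-4-acetoxycinnamoyl]-3-O-(4-methoxybenzyl)quinate | O=C(/C=C/c1ccc(OC(C)=O)cc1)O[C@@H]1[C@H](OCc2ccc(OC)cc2)C[C@@](O)(C(=O)OCc2ccc(OC)cc2)C[C@H]1OC(=O)/C=C/c1ccc(OC(C)=O)cc1 | intermediate
20 | 3-O-(4-methoxybenzyl) derivative of the target's 4-methoxybenzyl ester | O=C(/C=C/c1ccc(O)cc1)O[C@@H]1[C@H](OCc2ccc(OC)cc2)C[C@@](O)(C(=O)OCc2ccc(OC)cc2)C[C@H]1OC(=O)/C=C/c1ccc(O)cc1 | intermediate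
21 | target | O=C(/C=C/c1ccc(O)cc1)O[C@@H]1[C@H](O)C[C@@](O)(C(=O)O)C[C@H]1OC(=O)/C=C/c1ccc(O)cc1 | target

**Step count and risks**

Total step count: 14. Longest linear sequence: 12 steps (steps 1–9 and 12–14); steps 10 and 11 form the side branch to the acylating agent.

Steps most likely to fail:

Step 5 (key step). The bromonium ion may be intercepted by water (bromohydrin) or, on its other face, by the tertiary C1 hydroxyl across the ring (transannular ether), and the secondary bromide formed may then eliminate sluggishly in step 6. The fallback changes the electrophile and the way the alkene is regenerated. From acid 8, phenylselenolactonisation (PhSeCl, Et3N, CH2Cl2, −78 °C), which is reversible and funnels to the γ-lactone, should give (1S,4R,5R)-1-hydroxy-4-(phenylselanyl)-6-oxabicyclo[3.2.1]octan-7-one F1. Oxidation with H2O2 in THF at 0 °C → rt and syn-elimination of the selenoxide, which proceeds away from the oxygen-bearing C5, should then give the C3=C4 alkene. This replaces steps 5 and 6 and rejoins the route at compound 10.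

Step 8. The tin-activated alkylation may occur at the axial O4 or at both oxygens, or the tin alkoxide may attack the lactone during stannylene formation, giving regioisomers that are hard to separate. The fallback distinguishes O3 by size instead of tin activation. From quinide 11, TBDPSCl and imidazole in DMF at 0 °C should silylate only the equatorial secondary hydroxyl to give 3-O-(tert-butyldiphenylsilyl)quinide F2; the bulky silyl group is chosen because it is slow to migrate to O4 under base. CsOH and then PMBCl as in step 9 should give 4-methoxybenzyl 3-O-(tert-butyldiphenylsilyl)quinate F3. Acylation with 18 as in step 12 should give 4-methoxybenzyl 4,5-bis-O-[(E)-4-acetoxycinnamoyl]-3-O-(tert-butyldiphenylsilyl)quinate F4, and hydrazine acetate as in step 13 should give the 3-O-(tert-butyldiphenylsilyl) derivative F5 of the target's 4-methoxybenzyl ester. HF·pyridine in THF should remove the silyl ether to give the target's 4-methoxybenzyl ester F6, and TFA/anisole at 0 °C should cleave the PMB ester, rejoining the route at target 21.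

Step 12. Acylation of O4, which is flanked by the axial O3 ether and the new O5 ester, may stall at the mono-ester stage, and forcing it may bring acylation of O1 or loss of the acid chloride by side reactions. The fallback builds the cinnamoyl units on the ring instead of transferring them. From diol 15, Meldrum's acid (2.5 equiv) in toluene at 90 °C should acylate both secondary hydroxyls to give 4-methoxybenzyl 4,5-bis-O-(carboxyacetyl)-3-O-(4-methoxybenzyl)quinate F7. A Knoevenagel–Doebner condensation with unprotected 4-hydroxybenzaldehyde (pyridine, piperidine cat., 50 °C) should then form both E-cinnamates with decarboxylation. No phenol protection is needed, migration is impossible with O3 blocked, and the route is rejoined at compound 20.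

**Further compounds**

F1 | step 5 | (1S,4R,5R)-1-hydroxy-4-(phenylselanyl)-6-oxabicyclo[3.2.1]octan-7-one | c1ccccc1[Se][C@@H]2CC[C@@](O)(C(=O)O3)C[C@H]23
F2 | step 8 | 3-O-(tert-butyldiphenylsilyl)quinide | O[C@@H]1[C@H](O[Si](c3ccccc3)(c3ccccc3)C(C)(C)C)C[C@@](O)(C(=O)O2)C[C@H]12
F3 | step 8 | 4-methoxybenzyl 3-O-(tert-butyldiphenylsilyl)quinate | O[C@@H]1[C@H](O[Si](c2ccccc2)(c2ccccc2)C(C)(C)C)C[C@@](O)(C(=O)OCc2ccc(OC)cc2)C[C@H]1O
F4 | step 8 | 4-methoxybenzyl 4,5-bis-O-[(E)-4-acetoxycinnamoyl]-3-O-(tert-butyldiphenylsilyl)quinate | O=C(/C=C/c1ccc(OC(C)=O)cc1)O[C@@H]1[C@H](O[Si](c2ccccc2)(c2ccccc2)C(C)(C)C)C[C@@](O)(C(=O)OCc2ccc(OC)cc2)C[C@H]1OC(=O)/C=C/c1ccc(OC(C)=O)cc1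
F5 | step 8 | 3-O-(tert-butyldiphenylsilyl) derivative of the target's 4-methoxybenzyl ester | O=C(/C=C/c1ccc(O)cc1)O[C@@H]1[C@H](O[Si](c2ccccc2)(c2ccccc2)C(C)(C)C)C[C@@](O)(C(=O)OCc2ccc(OC)cc2)C[C@H]1OC(=O)/C=C/c1ccc(O)cc1
F6 | step 8 | 4-methoxybenzyl ester of the target | O=C(/C=C/c1ccc(O)cc1)O[C@@H]1[C@H](O)C[C@@](O)(C(=O)OCc2ccc(OC)cc2)C[C@H]1OC(=O)/C=C/c1ccc(O)cc1
F7 | step 12 | 4-methoxybenzyl 4,5-bis-O-(carboxyacetyl)-3-O-(4-methoxybenzyl)quinate | OC(=O)CC(=O)O[C@@H]1[C@H](OCc2ccc(OC)cc2)C[C@@](O)(C(=O)OCc2ccc(OC)cc2)C[C@H]1OC(=O)CC(=O)O
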